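**Retrosynthetic overview**

1. The C8 tiglate and the C4 4-hydroxybenzoate go on last; the C6=C7 double bond and the C8 oxygen are carried as a 7,8-epoxide and released late by epoxide-to-allylic-alcohol isomerisation.
2. The C4 oxygen comes from a hydroxyl-directed reduction of a C4 ketone; the aryl ester is made by carbonylative esterification (aryl iodide + CO).
3. Key disconnection: the five-membered ring is closed by a radical conjugate addition/aldol (3+2) annulation of a ring-opened cyclopropanol onto an epoxy cycloheptenone, C8a–C1 by the radical and C3a–C3 by the aldol, setting C8a, C3a and C3 in one step.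
4. The epoxy enone comes from a meso cycloheptenone by enantioselective deprotonation/dehydrogenation and face-selective epoxidation.
5. Ring order: seven-membered ring first, by (4+3) cycloaddition of a hexadiene with an oxyallyl cation; five-membered ring second.

Convention: all bicyclic compounds carry the azulene locants of the target (C3 = carbinol carbon with the isopropyl group, C4 = benzoate carbon, C6 and C8a = methyl-bearing carbons, C8 = tiglate carbon).
Assumption: the lithium amide enantiomer is taken to be the one that gives the (6S)-dienone of Step 2.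
Assumption: the silyl-protected 4-iodophenol and tigloyl chloride are purchased; the silyl group is a protecting group.

**Route**

Step 1
Reactants: 1 1,1,3,3-tetrabromopropan-2-one; 2 (2E,4E)-hexa-2,4-diene
Product: 4 meso-(3R,6S)-3,6-dimethylcyclohept-4-en-1-one, via dibromo cycloadduct 3 (not isolated)
Conditions: Fe2(CO)9, benzene, 60 °C; then Zn–Cu couple, NH4Cl, MeOH, rt
Reagents that add atoms: none
Why: Noyori (4+3) cycloaddition of the iron-bound oxyallyl cation from 1 is suprafacial on the s-cis (E,E)-diene, so the two methyl groups end up cis (meso), and the two surplus bromines are then removed reductively.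

Step 2
Reactants: 4 meso-(3R,6S)-3,6-dimethylcyclohept-4-en-1-one
Product: 6 (6S)-3,6-dimethylcyclohepta-2,4-dien-1-one, via silyl enol ether 5 (not isolated)
Conditions: C2-symmetric lithium bis(1-phenylethyl)amide of the appropriate hand, LiCl, Me3SiCl, THF, −100 °C; then Pd(OAc)2 (1.05 equiv), MeCN, rt
Reagents that add atoms: none
Why: Enantioselective deprotonation of the meso ketone by the chiral lithium amide with in situ silyl trapping (Simpkins–Koga desymmetrisation) selects one enantiotopic α-methylene, and Saegusa–Ito oxidation of that enol ether removes the methine on the same side so that only the (6S) stereocentre remains.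

Step 3
Reactants: 6 (6S)-3,6-dimethylcyclohepta-2,4-dien-1-one
Product: 7 (1S,6S,7R)-2,6-dimethyl-8-oxabicyclo[5.1.0]oct-2-en-4-one
Conditions: mCPBA, CH2Cl2, 0 °C
Reagents that add atoms: 3-chloroperbenzoic acid, OOC(=O)c1cccc(Cl)c1
Why: Prilezhaev epoxidation occurs at the more electron-rich γ,δ-double bond of the dienone and on the face opposite to the adjacent allylic methyl group, so both epoxide carbons (the later C8–O bond) are set from the C6 stereocentre.

Step 4
Reactants: 8 methyl 2-methylpropanoate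
Product: 9 1-(propan-2-yl)cyclopropan-1-ol
Conditions: EtMgBr (2.2 equiv), Ti(OiPr)4 (cat.), Et2O, 0 °C to rt; aq. NH4Cl
Reagents that add atoms: ethylmagnesium bromide, CC[Mg]Br
Why: Kulinkovich cyclopropanation of the ester through a titanacyclopropane gives the tertiary cyclopropanol, and no stereocentre is formed.

Step 5
Reactants: 7 (1S,6S,7R)-2,6-dimethyl-8-oxabicyclo[5.1.0]oct-2-en-4-one; 9 1-(propan-2-yl)cyclopropan-1-ol
Product: 10 (3R,3aR,6S,7R,8S,8aR)-7,8-epoxy-3-hydroxy-6,8a-dimethyl-3-(propan-2-yl)octahydroazulen-4(1H)-one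
Conditions: 1,2,3,5-tetrakis(carbazol-9-yl)-4,6-dicyanobenzene (4CzIPN, 5 mol%), 2,4,6-collidine (20 mol%), MeCN, blue LEDs (450 nm), rt, the cyclopropanol added slowly by syringe pump
Reagents that add atoms: none
Why: Proposed new method: the excited photocatalyst and collidine oxidise the cyclopropanol O–H by proton-coupled electron transfer, the alkoxy radical opens to the primary β-keto radical, this adds (Giese) to the enone β-carbon C8a on the face opposite to the epoxide oxygen to make the C8a–C1 bond and the quaternary centre, the resulting α-keto radical is reduced by the photocatalyst radical anion to the C3a enolate (radical–polar crossover), and this enolate closes regiospecifically onto the pendant isopropyl ketone in a reversible intramolecular aldol in which the three-carbon tether reaches only its own face of C3a, so the ring is cis-fused, the isopropyl group sits on the convex face and the C3 hydroxyl is cis to the C4 carbonyl, the collidinium ion returning the proton so that the whole cascade is redox-neutral and all atoms of both partners end up in the product; the closest known reactions are photochemical cyclopropanol ring-opening/Giese additions and the amine-catalysed cyclopropanol–enal radical conjugate addition/aldol cascade to cyclopentanols.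

Step 6
Reactants: 10 (3R,3aR,6S,7R,8S,8aR)-7,8-epoxy-3-hydroxy-6,8a-dimethyl-3-(propan-2-yl)octahydroazulen-4(1H)-one
Product: 11 (3R,3aS,4S,6S,7R,8S,8aR)-7,8-epoxy-6,8a-dimethyl-3-(propan-2-yl)decahydroazulene-3,4-diol
Conditions: Me4NBH(OAc)3, AcOH/MeCN, −20 °C
Reagents that add atoms: none
Why: Evans–Saksena reduction, in which the triacetoxyborohydride exchanges onto the tertiary C3 hydroxyl and delivers hydride intramolecularly to the C4 ketone from the face of that hydroxyl, gives the 1,3-anti diol with the C4 hydroxyl cis to H3a.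

Step 7
Reactants: 11 (3R,3aS,4S,6S,7R,8S,8aR)-7,8-epoxy-6,8a-dimethyl-3-(propan-2-yl)decahydroazulene-3,4-diol; 12 tert-butyl(4-iodophenoxy)dimethylsilane
Product: 13 (3R,3aS,4S,6S,7R,8S,8aR)-7,8-epoxy-3-hydroxy-6,8a-dimethyl-3-(propan-2-yl)decahydroazulen-4-yl 4-[(tert-butyldimethylsilyl)oxy]benzoate
Conditions: Pd(OAc)2 (5 mol%), Xantphos, CO (1 atm), Et3N, DMAP (cat.), toluene, 80 °C
Reagents that add atoms: carbon monoxide, [C-]#[O+]
Why: Palladium-catalysed alkoxycarbonylation (oxidative addition of the aryl iodide to zerovalent palladium, CO insertion, acyl transfer) esterifies the only acylable hydroxyl, the secondary C4–OH, while the tertiary hydroxyl and the epoxide stay untouched and no stereocentre is affected.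

Step 8
Reactants: 13 (3R,3aS,4S,6S,7R,8S,8aR)-7,8-epoxy-3-hydroxy-6,8a-dimethyl-3-(propan-2-yl)decahydroazulen-4-yl 4-[(tert-butyldimethylsilyl)oxy]benzoate
Product: 15 (3R,3aS,4S,8R,8aR)-3,8-dihydroxy-6,8a-dimethyl-3-(propan-2-yl)-1,2,3,3a,4,5,8,8a-octahydroazulen-4-yl 4-[(tert-butyldimethylsilyl)oxy]benzoate, via bis-trimethylsilyl ether 14 (not isolated)
Conditions: Me3SiOTf (2.5 equiv), DBU (3 equiv), toluene, −78 °C to rt; then citric acid, MeOH, rt
Reagents that add atoms: none
Why: Noyori–Murata isomerisation of an epoxide to an allyl silyl ether, in which triflate opens the silylated epoxide at the less hindered C7 with inversion and DBU removes the anti-periplanar H6, forms the C6=C7 double bond while the C8 oxygen keeps its configuration, and mild acid then cleaves the two trimethylsilyl ethers but not the aryl silyl ether.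

Step 9
Reactants: 15 (3R,3aS,4S,8R,8aR)-3,8-dihydroxy-6,8a-dimethyl-3-(propan-2-yl)-1,2,3,3a,4,5,8,8a-octahydroazulen-4-yl 4-[(tert-butyldimethylsilyl)oxy]benzoate; 16 (2E)-2-methylbut-2-enoyl chloride
Product: 17 (3R,3aS,4S,8R,8aR)-3-hydroxy-6,8a-dimethyl-8-{[(2E)-2-methylbut-2-enoyl]oxy}-3-(propan-2-yl)-1,2,3,3a,4,5,8,8a-octahydroazulen-4-yl 4-[(tert-butyldimethylsilyl)oxy]benzoate
Conditions: pyridine, DMAP (cat.), CH2Cl2, 40 °C
Reagents that add atoms: none
Why: DMAP-catalysed acylation takes place at the only secondary hydroxyl (allylic C8–OH) with retention, because the tertiary C3 hydroxyl is too hindered to be acylated.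

Step 10
Reactants: 17 (3R,3aS,4S,8R,8aR)-3-hydroxy-6,8a-dimethyl-8-{[(2E)-2-methylbut-2-enoyl]oxy}-3-(propan-2-yl)-1,2,3,3a,4,5,8,8a-octahydroazulen-4-yl 4-[(tert-butyldimethylsilyl)oxy]benzoate
Product: 18 (3R,3aS,4S,8R,8aR)-3-hydroxy-6,8a-dimethyl-8-{[(2E)-2-methylbut-2-enoyl]oxy}-3-(propan-2-yl)-1,2,3,3a,4,5,8,8a-octahydroazulen-4-yl 4-hydroxybenzoate
Conditions: Bu4NF, AcOH, THF, 0 °C
Reagents that add atoms: none
Why: Fluoride-mediated desilylation buffered with acetic acid cleaves the aryl silyl ether and frees the phenol without touching the two esters or any stereocentre.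

**Compound list**

1 | 1,1,3,3-tetrabromopropan-2-one | BrC(Br)C(=O)C(Br)Br | starting material
2 | (2E,4E)-hexa-2,4-diene | C/C=C/C=C/C | starting material
3 | 2,7-dibromo-3,6-dimethylcyclohept-4-en-1-one (3,6-cis; bromine-bearing centres as a mixture) | O=C1C(Br)[C@H](C)C=C[C@H](C)C1Br | intermediate
4 | meso-(3R,6S)-3,6-dimethylcyclohept-4-en-1-one | O=C1C[C@H](C)C=C[C@H](C)C1 | intermediate
5 | trimethyl{[(3S,6S)-3,6-dimethylcyclohepta-1,4-dien-1-yl]oxy}silane | C[Si](C)(C)OC1=C[C@@H](C)C=C[C@@H](C)C1 | intermediate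
6 | (6S)-3,6-dimethylcyclohepta-2,4-dien-1-one | O=C1C=C(C)C=C[C@@H](C)C1 | intermediate
7 | (1S,6S,7R)-2,6-dimethyl-8-oxabicyclo[5.1.0]oct-2-en-4-one | O=C1C=C(C)[C@@H]2O[C@@H]2[C@@H](C)C1 | intermediate
8 | methyl 2-methylpropanoate | COC(=O)C(C)C | starting material
9 | 1-(propan-2-yl)cyclopropan-1-ol | CC(C)C1(O)CC1 | intermediate
10 | (3R,3aR,6S,7R,8S,8aR)-7,8-epoxy-3-hydroxy-6,8a-dimethyl-3-(propan-2-yl)octahydroazulen-4(1H)-one | O=C1C[C@H](C)[C@H]2O[C@H]2[C@]3(C)CC[C@@](O)(C(C)C)[C@H]13 | intermediate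
11 | (3R,3aS,4S,6S,7R,8S,8aR)-7,8-epoxy-6,8a-dimethyl-3-(propan-2-yl)decahydroazulene-3,4-diol | O[C@H]1C[C@H](C)[C@H]2O[C@H]2[C@]3(C)CC[C@@](O)(C(C)C)[C@H]13 | intermediate
12 | tert-butyl(4-iodophenoxy)dimethylsilane | CC(C)(C)[Si](C)(C)Oc1ccc(I)cc1 | starting material
13 | (3R,3aS,4S,6S,7R,8S,8aR)-7,8-epoxy-3-hydroxy-6,8a-dimethyl-3-(propan-2-yl)decahydroazulen-4-yl 4-[(tert-butyldimethylsilyl)oxy]benzoate | CC(C)(C)[Si](C)(C)Oc4ccc(cc4)C(=O)O[C@H]1C[C@H](C)[C@H]2O[C@H]2[C@]3(C)CC[C@@](O)(C(C)C)[C@H]13 | intermediate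
14 | (3R,3aS,4S,8R,8aR)-6,8a-dimethyl-3-(propan-2-yl)-3,8-bis[(trimethylsilyl)oxy]-1,2,3,3a,4,5,8,8a-octahydroazulen-4-yl 4-[(tert-butyldimethylsilyl)oxy]benzoate | C[Si](C)(C)O[C@@H]1C=C(C)C[C@H](OC(=O)c2ccc(O[Si](C)(C)C(C)(C)C)cc2)[C@@H]3[C@@]1(C)CC[C@@]3(O[Si](C)(C)C)C(C)C | intermediate
15 | (3R,3aS,4S,8R,8aR)-3,8-dihydroxy-6,8a-dimethyl-3-(propan-2-yl)-1,2,3,3a,4,5,8,8a-octahydroazulen-4-yl 4-[(tert-butyldimethylsilyl)oxy]benzoate | O[C@@H]1C=C(C)C[C@H](OC(=O)c2ccc(O[Si](C)(C)C(C)(C)C)cc2)[C@@H]3[C@@]1(C)CC[C@@]3(O)C(C)C | intermediate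
16 | (2E)-2-methylbut-2-enoyl chloride | C/C=C(\C)C(Cl)=O | starting material
17 | (3R,3aS,4S,8R,8aR)-3-hydroxy-6,8a-dimethyl-8-{[(2E)-2-methylbut-2-enoyl]oxy}-3-(propan-2-yl)-1,2,3,3a,4,5,8,8a-octahydroazulen-4-yl 4-[(tert-butyldimethylsilyl)oxy]benzoate | C/C=C(\C)C(=O)O[C@@H]1C=C(C)C[C@H](OC(=O)c2ccc(O[Si](C)(C)C(C)(C)C)cc2)[C@@H]3[C@@]1(C)CC[C@@]3(O)C(C)C | intermediate
18 | (3R,3aS,4S,8R,8aR)-3-hydroxy-6,8a-dimethyl-8-{[(2E)-2-methylbut-2-enoyl]oxy}-3-(propan-2-yl)-1,2,3,3a,4,5,8,8a-octahydroazulen-4-yl 4-hydroxybenzoate | C/C=C(\C)C(=O)O[C@@H]1C=C(C)C[C@H](OC(=O)c2ccc(O)cc2)[C@@H]2[C@@]1(C)CC[C@@]2(O)C(C)C | target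

**Step count**

Total step count: 10. Longest linear sequence: 9 steps (1 and 2 to 18 through Steps 1–3 and 5–10; Step 4 is a one-step side branch).

**The three steps most likely to fail, each with a fallback**

Step 5 is the most uncertain: a primary radical must add intermolecularly to a β,β-disubstituted enone, and the enolate must close the ring before it is protonated. The two partners are used in equimolar amounts, the cyclopropanol being fed in slowly to keep the radical concentration low. The fallback sets out from 7 and comes back at 10, replacing the one-flask cascade by two separate stages with a different three-carbon building block. 1-Iodo-4-methylpentan-3-one is added to 7 in a chain Giese reaction ((Me3Si)3SiH, Et3B, air, toluene, 0 °C), the α-keto radical taking hydrogen from the silane, to give the epoxy diketone (1S,2R,6S,7R)-2,6-dimethyl-2-(4-methyl-3-oxopentyl)-8-oxabicyclo[5.1.0]octan-4-one F1. An equilibrating aldol closure (K2CO3, MeOH, 0 °C) then gives 10 under thermodynamic control, the five-membered β-hydroxy ketone being the only unstrained aldol product.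

Step 8 can go wrong through cationic rearrangement next to the quaternary centre or through attack of the C3 oxygen on the activated epoxide. The fallback sets out from 13 and comes back at 17, so 15 and Step 9 are bypassed. MgBr2·OEt2 (Et2O, 0 °C) opens the epoxide at the less hindered C7 with inversion to give the bromohydrin (3R,3aS,4S,6S,7S,8S,8aR)-7-bromo-3,8-dihydroxy-6,8a-dimethyl-3-(propan-2-yl)decahydroazulen-4-yl 4-[(tert-butyldimethylsilyl)oxy]benzoate F2. Acylation of its C8 hydroxyl with 16 (pyridine, DMAP) gives the bromo tiglate (3R,3aS,4S,6S,7S,8S,8aR)-7-bromo-3-hydroxy-6,8a-dimethyl-8-{[(2E)-2-methylbut-2-enoyl]oxy}-3-(propan-2-yl)decahydroazulen-4-yl 4-[(tert-butyldimethylsilyl)oxy]benzoate F3. DBU (toluene, 80 °C) then removes HBr in an anti elimination; only H6 is anti-periplanar to the C7–Br bond, so the C6=C7 alkene of 17 results.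

Step 2 may give insufficient enantiomeric excess on the flexible seven-membered ring. The fallback sets out from 4 and comes back at 6, replacing the chiral base by enamine catalysis. A desymmetrising α-selenenylation of 4 with N-(phenylselanyl)phthalimide and (S)-2-{[(trifluoromethyl)sulfonyl]aminomethyl}pyrrolidine (20 mol%, CH2Cl2, rt) gives the selenide (2R,3S,6S)-3,6-dimethyl-2-(phenylselanyl)cyclohept-4-en-1-one F4, with selenium trans to the neighbouring methyl group. Oxidation (H2O2, pyridine, CH2Cl2, 0 °C) and syn elimination of the selenoxide towards the adjacent methine then gives 6.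

**Further compounds**

F1 | step 5 | (1S,2R,6S,7R)-2,6-dimethyl-2-(4-methyl-3-oxopentyl)-8-oxabicyclo[5.1.0]octan-4-one | O=C1C[C@H](C)[C@H]2O[C@H]2[C@](C)(CCC(=O)C(C)C)C1
F2 | step 8 | (3R,3aS,4S,6S,7S,8S,8aR)-7-bromo-3,8-dihydroxy-6,8a-dimethyl-3-(propan-2-yl)decahydroazulen-4-yl 4-[(tert-butyldimethylsilyl)oxy]benzoate | CC(C)(C)[Si](C)(C)Oc4ccc(cc4)C(=O)O[C@H]1C[C@H](C)[C@H](Br)[C@@H](O)[C@]2(C)CC[C@@](O)(C(C)C)[C@H]12
F3 | step 8 | (3R,3aS,4S,6S,7S,8S,8aR)-7-bromo-3-hydroxy-6,8a-dimethyl-8-{[(2E)-2-methylbut-2-enoyl]oxy}-3-(propan-2-yl)decahydroazulen-4-yl 4-[(tert-butyldimethylsilyl)oxy]benzoate | CC(C)(C)[Si](C)(C)Oc4ccc(cc4)C(=O)O[C@H]1C[C@H](C)[C@H](Br)[C@@H](OC(=O)/C(C)=C/C)[C@]2(C)CC[C@@](O)(C(C)C)[C@H]12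
F4 | step 2 | (2R,3S,6S)-3,6-dimethyl-2-(phenylselanyl)cyclohept-4-en-1-one | O=C1[C@H]([Se]c2ccccc2)[C@@H](C)C=C[C@@H](C)C1
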